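Time is where I started. Between 2.00 h and 4.00 h of the teal run, the J still to come (reckoned from the last reading, 43.5%) fell from 23 percentage points to 9.7 points. J is made from L, so I read this decay as the half-life h of L in teal, all its losses together.

| flask | Q | L | Z | remark |
|---|---|---|---|---|
| teal | 0.034 M | 0.040 M | 0.50 mM | run made earlier |
| red | 0.075 M | 0.040 M | 0.50 mM | run made earlier |
| flask | 0.050 M | 0.0400 M | 0.50 mM |  |

- teal (time / h: J / %, Q / %): 0.833: 8.8, 83.9; 1.33: 13.5, 78.6; 2.00: 20.6, 69.2; 4.00: 33.8, 50.6; 6.00: 40.7, 40.0; 10.0: 43.5, 30.1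
- red (time / h: J / %, Q / %): 1.50: 14.2, 79.0; 3.00: 20.4, 64.0; 5.00: 27.2, 54.1; 6.00: 25.6, 50.2; 8.00: 26.2, 45.8; 10.0: 26.1, 41.4

(each reading ± 1 percentage point)

- reactions considered so far: L + D -> Z + J; L -> E; Z + X <-> D; Q + Z <-> Z + X
- no earlier run changes the charge of Z; that part of a forecast is a guess

- factor on the rate of making J when 50% of the Q are converted if Z is charged twice over
- factor on the rate when 50% of the Q are converted if Z is charged at 0.10 mM instead

h = 1.61 h

Q stood at 50.6% after 4.00 h in teal and at 50.2% after 6.00 h in red. Interpolating on the charge of Q, I put the time T to 50% conversion in the flask at: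

T = 4.78 h

I turned the question round. With the share of catalyst held as D kept fixed, the rate would simply follow the charge of Z if L stood nearly untouched at that moment, with T far below h. But in this flask I reckoned T longer than h. So I carried n, the number of half-lives of L that pass before the marked conversion:

n = T / h = 2.96, so by this reckoning L left 12.9%

My guess, which no run tests, was that T goes inversely with Z, while h and the share of catalyst held as D stay put. The factor is then the charge ratio times two to the power of the half-lives saved:

twice the Z: 1.48 half-lives saved, factor 5.58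

0.10 mM of Z: 11.8 half-lives added, factor 5.42 × 10⁻⁵

The forecast, reckoned differently, gave 3.6 and 5.000 × 10⁻⁴, saying “the ratio is about zero”.

The simulation gave 5.11 and 1.09 × 10⁻⁷.

    L + D → Z + J (k = 38.0 M⁻¹ min⁻¹)
    L → E (k = 0.00520 min⁻¹)
    Z + X ⇌ D (K = 77.0 M⁻¹, k = 1600 M⁻¹ min⁻¹)
    Q + Z ⇌ Z + X (K = 1.40, k = 7.30 M⁻¹ min⁻¹)

In the flask, where L was the limiting reagent with 0.37% of its charge left after 8.00 h, 50% conversion came at 4.86 h, against a half-life of L through E by itself of 2.2 h at 8.00 h, and the simulated 5.11, read back through the doubling line, gives n = 2.71 against my 2.96. With 0.10 mM of Z the simulated factor lies below my 5.42 × 10⁻⁵, and its 1.09 × 10⁻⁷, read back the same way, stands for n = 5.20.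

The data stem from a simulated flask for an exercise, noise included.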